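## The problem

Target 24 is a single cyclohexane ring with a cis-fused oxirane in which every ring carbon is a stereocentre; the numbering used throughout is C1 for the fully substituted oxirane carbon bearing the benzoyloxymethyl carbon C7, C2 and C3 for the acetate carbons, C4 and C5 for the carbinol carbons, and C6 for the oxirane CH. The oxirane oxygen (O1) is cis to O2; the pairs O2/O3, O3/O4 and O4/O5 are trans; and O5 is trans to the oxirane oxygen at C6. C2, C3 and C4 form a D-xylo triad that a sugar can supply. In an open chain C2 can control the quaternary C1 by 1,2-induction, and once the ring exists C1 and C4 together can steer a reagent onto C5 and C6. C1 is the demanding centre, because a fully substituted carbinol cannot be corrected afterwards. The oxygens must also be told apart: O2 and O3 end acetylated, O4 and O5 free, O7 benzoylated. The oxirane and three esters next to free hydroxyls will not tolerate base (acyl migration from O3 to O4 or onto an O1 alkoxide, ester hydrolysis) or strong nucleophiles, so the esters must enter late and the last steps must run at or below neutral pH. The opening is that C5 and C6 are neighbours whose oxygens can both come from one cis-diol (O5 kept, O6 displaced by O1 with inversion), and before that they can be the two carbons of a ring alkene, which is what ring-closing metathesis of an octa-1,7-diene holding C1 to C4 delivers.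

## Retrosynthesis

**From 24 back to cyclohexene 18.** The oxirane C6–O1 bond and the C5–O and C6–O bonds are cut: 24 comes from silyl ether 23, 23 from cyclic sulfate 21, 21 from cis-diol 19, and 19 from alkene 18. The neighbouring option, epoxidation of C5=C6 from the upper face followed by a Payne shift, needs a peracid to approach anti to a hydroxyl that normally directs it syn. Osmylation anti to allylic oxygen is the dependable polarity. The cyclic sulfate also removes any question of which hydroxyl leaves, since O1 can reach only C6. Two stereocentres and the oxirane are exchanged for one alkene. The forward steps must osmylate on the face opposite O1 and O4, close the ring faster than acyl groups shuffle, and free O5 and O4 without harming the oxirane.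

**From 18 back to 15.** No skeletal bond is cut; the acetates on O2 and O3 are replaced by 4-methoxybenzyl ethers (18 from triol 16, 16 from 15). Acetates cannot pass the organometallic steps, and their stand-in must come off without acid or fluoride because O4 carries a silyl ether and C1 a tertiary allylic alcohol. Oxidative cleavage meets this. O4 stays silylated to the end so that it cannot compete with O1 in opening the cyclic sulfate.

**From 15 back to diene 14.** The C5=C6 bond is cut by ring-closing metathesis. Closing the ring at C1–C2 or C1–C6 by carbonyl addition would create the quaternary centre in the cyclisation itself, with uncertain control. The C5=C6 bond carries no stereochemistry and is the alkene needed next. Precursor 14 is an open chain whose four stereocentres can be set one at a time. The forward reaction has to cyclise two hindered vinyl groups in the presence of a free tertiary allylic hydroxyl without oligomerising.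

**From 14 back to aldehyde 6.** The benzoate is removed (14 from diol 12), then the C1–C7 bond (12 from enone 9 and silane 10), then the C1–C6 bond (9 from alcohol 8, 8 from aldehyde 6 and vinylmagnesium bromide 7). The two carbon substituents on C1 can be introduced in either order, and the order decides the configuration. A ketone already carrying C7, attacked by a vinyl Grignard reagent, would have to react anti to the C2–O bond (Felkin–Anh); magnesium chelation by the α-ether oxygen, the usual course for α-alkoxy ketones, gives the C1 epimer instead. With the vinyl group on the ketone 9 and C7 as the nucleophile, the same chelate delivers C7 to the face of C2–H and gives the required C1. The silylmethyl Grignard reagent from 10 is a hydroxymethyl anion equivalent that leaves O7 free for direct benzoylation. The carbinol centre of 8 is erased on oxidation, so its configuration does not matter.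

**From 6 back to glucoside 1.** Aldehyde 6 is a 5,6-dideoxy-D-xylo-hex-5-enose. A pentose with the same triad would need its C1 masked as a dithioacetal, its C5 oxidised and methylenated, and O4 singled out, which costs several more operations. The methyl 6-deoxy-6-iodo-α-D-glucopyranoside 5 has the same configuration at C2 to C4, and one reductive fragmentation cuts C5–O5 and releases both the C1 aldehyde and the C5 vinyl group. Iodide 5 comes from 4 (silylation of O4), 4 from diol 3 (iodination of O6), 3 from 2 (acetal removal) and 2 from commercial 1, whose benzylidene acetal already separates O4 and O6 from O2 and O3.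

## Roads not taken

**Alternative 1:** The carbocycle is bought as an arene and the C1–O and C2–O bonds are made enzymatically. Whole cells of a Ralstonia eutropha B9 mutant, which has the benzoate 1,2-dioxygenase but not the diol dehydrogenase, add both atoms of O2 to benzoic acid A1. The product of this key step is (1S,2R)-1,2-dihydroxycyclohexa-3,5-diene-1-carboxylic acid A2.
- Merits: one step from A1 gives the ring, the quaternary C1 with its one-carbon branch, and C2, with O1 and O2 cis and in the absolute configuration of 24. On paper this is far shorter than ten steps to carbocycle 15.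
- Weak points: four more oxygens (O3 to O6) must be added to the diene of A2 with three trans relationships, and O2/O3 must still be distinguished from O4/O5. Diene A2 re-aromatises readily by dehydration. The step needs fermentation with a mutant strain.
- Comparison: if the whole-cell oxidation is at hand, the road through A2 is probably shorter overall. The chosen plan offers O2, O3 and O4 already in place and differentiated from the sugar, and uses only shelf reagents.

**Alternative 2:** The C1–O and C4–O bonds are cut together. Singlet oxygen adds across C1 and C4 of the diene [(5S,6S)-5,6-bis(acetyloxy)cyclohexa-1,3-dien-1-yl]methyl benzoate A3, closing the 2,3-dioxabicyclo[2.2.2]octene endoperoxide A4. Reductive cleavage of the O–O bond of A4 would give ene-diol A5, which is 18 without its silyl group.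
- Merits: two C–O bonds form in one step on the same face, and the alkene of A4 is left at C5=C6, so the end game is the one used here. O1 and O4 are tied together by the bridge; here the chosen plan is inferior, since it sets them in separate steps.
- Weak points: A3 has one acetoxy group on each face, so nothing clearly biases the face of cycloaddition. Enantiopure A3 is itself a multistep target. In A5 the free O4 hydroxyl is anti to O5 and would compete with O1 when the cyclic sulfate is opened, so a protection step returns.
- Comparison: the chosen plan sets C1 by a chelate model and C2 to C4 by purchase, and O4 arrives protected.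

**Alternative 3:** The oxirane C6–O1 bond is cut in a desymmetrising Payne rearrangement. A chiral cobalt triflate complex of N,N'-bis(3,5-di-tert-butylsalicylidene)-1,2-cyclohexanediamine (trivalent cobalt) would activate one of the two enantiotopic oxiranes of meso bis-epoxyquinol A6. The C1 hydroxyl then attacks C6, giving A7 with the C1–C6 oxirane, the C5 hydroxyl, a C4 ketone and an intact C2–C3 oxirane.
- Merits: no chiral pool and the fewest steps on paper; A6 could be reached from an achiral aromatic precursor, and the catalyst sets the absolute configuration.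
- Weak points: the Payne shift is reversible, and its reverse leads from A7 back to meso A6, which threatens the enantiomeric purity. The C4 ketone of A7 must then be reduced to the correct face. The C2–C3 oxirane must be opened by oxygen at C2, the carbon next to the quaternary centre, while the other oxirane survives.
- Comparison: step count favours this road, but it has three unsolved selectivities. The chosen route answers each with a standard reaction.

Key step: step 10

Remark on the chemistry: 1 is taken as a purchasable material; carbocycles are numbered as in 24 rather than by lowest locants; PMB = 4-methoxybenzyl, TBS = tert-butyldimethylsilyl.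

## Route

Step 1
Reactants: 1 methyl 4,6-O-[(R)-benzylidene]-α-D-glucopyranoside
Product: 2 methyl 4,6-O-[(R)-benzylidene]-2,3-bis-O-(4-methoxybenzyl)-α-D-glucopyranoside
Conditions: NaH, PMBCl, Bu4NI (cat.), DMF, 0 °C to rt
Reagents that add atoms: 4-methoxybenzyl chloride, COc1ccc(CCl)cc1
Why: Williamson etherification of the two free secondary hydroxyls; the acetal keeps O4 and O6 apart from O2 and O3, and no stereocentre is touched.

Step 2
Reactants: 2 benzylidene acetal bis-PMB ether
Product: 3 methyl 2,3-bis-O-(4-methoxybenzyl)-α-D-glucopyranoside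
Conditions: p-TsOH·H2O (cat.), MeOH/CH2Cl2, rt
Reagents that add atoms: none
Why: Acid-catalysed transacetalisation to methanol removes the benzylidene group; PMB ethers and the methyl glycoside are stable to these conditions.

Step 3
Reactants: 3 4,6-diol
Product: 4 methyl 6-deoxy-6-iodo-2,3-bis-O-(4-methoxybenzyl)-α-D-glucopyranoside
Conditions: I2, PPh3, imidazole, toluene, 70 °C
Reagents that add atoms: iodine, II
Why: Garegg–Samuelsson iodination (Appel type); the primary hydroxyl is displaced far faster than the hindered secondary O4 hydroxyl.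

Step 4
Reactants: 4 6-iodo alcohol
Product: 5 methyl 4-O-(tert-butyldimethylsilyl)-6-deoxy-6-iodo-2,3-bis-O-(4-methoxybenzyl)-α-D-glucopyranoside
Conditions: TBSOTf, 2,6-lutidine, CH2Cl2, 0 °C
Reagents that add atoms: tert-butyldimethylsilyl trifluoromethanesulfonate, CC(C)(C)[Si](C)(C)OS(=O)(=O)C(F)(F)F
Why: Silylation of the remaining secondary hydroxyl with the reactive triflate; from here O4 is distinct from O2 and O3 for the rest of the route.

Step 5
Reactants: 5 silylated iodide
Product: 6 (2R,3R,4R)-4-[(tert-butyldimethylsilyl)oxy]-2,3-bis[(4-methoxybenzyl)oxy]hex-5-enal (a 5,6-dideoxy-D-xylo-hex-5-enose)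
Conditions: Zn dust (activated), THF/H2O 4:1, sonication, 40 °C
Reagents that add atoms: none
Why: Bernet–Vasella reductive fragmentation: Zn inserts into the C–I bond, β-elimination expels the ring oxygen to form the C5 vinyl group, and the hemiacetal anion loses methoxide to give the C1 aldehyde; C2 to C4 are untouched.

Step 6
Reactants: 6 aldehyde; 7 vinylmagnesium bromide
Product: 8 (3RS,4S,5R,6R)-6-[(tert-butyldimethylsilyl)oxy]-4,5-bis[(4-methoxybenzyl)oxy]octa-1,7-dien-3-ol (both C3 epimers)
Conditions: CH2=CHMgBr, THF, −78 °C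
Reagents that add atoms: vinylmagnesium bromide 7, C=C[Mg]Br
Why: Grignard addition to the aldehyde forms the C1–C6 bond; the new carbinol centre is oxidised in step 7, so both epimers are carried on.

Step 7
Reactants: 8 allylic alcohols
Product: 9 (4R,5R,6R)-6-[(tert-butyldimethylsilyl)oxy]-4,5-bis[(4-methoxybenzyl)oxy]octa-1,7-dien-3-one
Conditions: Dess–Martin periodinane, NaHCO3, CH2Cl2, 0 °C to rt
Reagents that add atoms: none
Why: Buffered Dess–Martin oxidation of an allylic alcohol; it is mild enough to leave the α-alkoxy stereocentre and the β-alkoxy group (no epimerisation, no elimination).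

Step 8
Reactants: 9 vinyl ketone; 10 (chloromethyl)(isopropoxy)dimethylsilane
Product: 12 (2R,3R,4R,5R)-5-[(tert-butyldimethylsilyl)oxy]-2-ethenyl-3,4-bis[(4-methoxybenzyl)oxy]hept-6-ene-1,2-diol, via β-silyl carbinol 11 (not isolated)
Conditions: (iPrO)Me2SiCH2MgCl (from 10, Mg, THF), THF, −78 °C; then KF, KHCO3, 30% H2O2, THF/MeOH, rt
Reagents that add atoms: (isopropoxydimethylsilyl)methylmagnesium chloride made from 10, CC(C)O[Si](C)(C)C[Mg]Cl; hydrogen peroxide, OO
Why: Chelation-controlled 1,2-addition of an α-silyl Grignard reagent: Mg bridges the carbonyl oxygen and the C2 ether oxygen (Cram chelate), and C7 enters from the face of C2–H, opposite C3, which sets C1. Tamao oxidation then turns the C–Si bond into the C7 hydroxyl.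

Step 9
Reactants: 12 diol; 13 benzoyl chloride
Product: 14 (2R,3R,4R,5R)-5-[(tert-butyldimethylsilyl)oxy]-2-ethenyl-2-hydroxy-3,4-bis[(4-methoxybenzyl)oxy]hept-6-en-1-yl benzoate
Conditions: BzCl, pyridine, CH2Cl2, −20 to 0 °C
Reagents that add atoms: benzoyl chloride 13, O=C(Cl)c1ccccc1
Why: Acylation of a primary hydroxyl in the presence of a tertiary one, which does not react under these conditions.

Step 10
Reactants: 14 octa-1,7-diene with free tertiary C1 hydroxyl
Product: 15 [(1R,2R,3R,4R)-4-[(tert-butyldimethylsilyl)oxy]-1-hydroxy-2,3-bis[(4-methoxybenzyl)oxy]cyclohex-5-en-1-yl]methyl benzoate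
Conditions: second-generation Grubbs catalyst (H2IMes)(PCy3)Cl2Ru=CHPh (5 mol%), CH2Cl2 (0.005 M), 40 °C
Reagents that add atoms: none
Why: The ruthenium benzylidene exchanges with one terminal vinyl group, probably the one next to the free tertiary hydroxyl, to give a ruthenium alkylidene with loss of styrene; [2+2] cycloaddition with the second vinyl group gives a ruthenacyclobutane whose cycloreversion releases 15 and Ru=CH2, which carries the chain and ends as ethene. The closest known reaction type is ring-closing metathesis of sugar-derived octa-1,7-dienes with allylic oxygen substituents and a tertiary allylic alcohol, as used for carbasugar cyclohexenes. The one ring closed is the six-membered carbocycle, formed by metathesis between C5 and C6, and its size allows only the cis alkene. No stereocentre is formed or touched, so C1 to C4 arrive in 15 as set in 14. The selectivity needed is cyclisation over acyclic diene oligomerisation: both alkenes are vinyl groups flanked by a quaternary or a silyloxy-bearing carbon, which slows intermolecular coupling, the four contiguous substituted carbons favour folded conformers, and high dilution does the rest. A tertiary allylic alcohol cannot be isomerised to a ketone by ruthenium hydrides, and loss of ethene makes the closure irreversible.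

Step 11
Reactants: 15 cyclohexene bis-PMB ether
Product: 16 [(1R,2R,3R,4R)-4-[(tert-butyldimethylsilyl)oxy]-1,2,3-trihydroxycyclohex-5-en-1-yl]methyl benzoate
Conditions: DDQ, CH2Cl2/pH 7 phosphate buffer 10:1, 0 °C to rt
Reagents that add atoms: none
Why: Oxidative PMB cleavage (hydride abstraction by DDQ, hydrolysis of the oxocarbenium ion); silyl ether, benzoate and alkene are inert, and the wet medium hydrolyses any 4-methoxybenzylidene acetal formed with the neighbouring O1 hydroxyl.

Step 12
Reactants: 16 triol; 17 acetic anhydride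
Product: 18 [(1R,2R,3R,4R)-2,3-bis(acetyloxy)-4-[(tert-butyldimethylsilyl)oxy]-1-hydroxycyclohex-5-en-1-yl]methyl benzoate
Conditions: Ac2O, pyridine, DMAP (cat.), CH2Cl2, 0 °C to rt
Reagents that add atoms: acetic anhydride 17, CC(=O)OC(C)=O
Why: Acetylation of the two secondary hydroxyls; the tertiary C1 hydroxyl is not acylated at this temperature.

Step 13
Reactants: 18 cyclohexene diacetate
Product: 19 [(1S,2R,3R,4R,5S,6R)-2,3-bis(acetyloxy)-4-[(tert-butyldimethylsilyl)oxy]-1,5,6-trihydroxycyclohexyl]methyl benzoate
Conditions: OsO4 (cat.), NMO, acetone/H2O, rt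
Reagents that add atoms: osmium tetroxide, O=[Os](=O)(=O)=O; N-methylmorpholine N-oxide, C[N+]1([O-])CCOCC1; water, O
Why: Upjohn dihydroxylation; suprafacial addition anti to both allylic oxygen substituents (the pseudoaxial C1 hydroxyl and the C4 silyloxy group lie on the lower face) places O5 and O6 on the upper face. This sets C5 for good and gives C6 the configuration that is inverted in step 15.

Step 14
Reactants: 19 triol
Product: 21 [(1R,2R,3R,4S,5R,6R)-2,3-bis(acetyloxy)-4-[(tert-butyldimethylsilyl)oxy]-1-hydroxy-5,6-(sulfonyldioxy)cyclohexyl]methyl benzoate (5,6-cyclic sulfate), via cyclic sulfite 20 (not isolated)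
Conditions: SOCl2, Et3N, CH2Cl2, 0 °C; then RuCl3·xH2O (cat.), NaIO4, MeCN/CH2Cl2/H2O, 0 °C
Reagents that add atoms: thionyl chloride, O=S(Cl)Cl; sodium periodate, [Na+].[O-]I(=O)(=O)=O
Why: Cyclic sulfite formation takes the cis-5,6-diol, because the two secondary hydroxyls are sulfinylated and bridged far faster than the hindered tertiary C1 hydroxyl reacts, and a trans-fused ring across O1/O6 would be more strained. RuO4-catalysed oxidation then gives the cyclic sulfate without touching the tertiary hydroxyl.

Step 15
Reactants: 21 cyclic sulfate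
Product: 23 [(1S,2R,3R,4R,5S,6S)-2,3-bis(acetyloxy)-4-[(tert-butyldimethylsilyl)oxy]-5-hydroxy-7-oxabicyclo[4.1.0]heptan-1-yl]methyl benzoate, via epoxy sulfate 22 (not isolated)
Conditions: DBU, THF, 0 °C to rt; then H2SO4 (cat.), H2O (1 equiv), THF, rt
Reagents that add atoms: none
Why: Intramolecular SN2 opening of the cyclic sulfate (3-exo-tet): O1 and the C6–O bond are trans-diaxial and only C6 is within reach, so the oxirane forms with inversion at C6 and O5 remains as a sulfate monoester. Catalytic acid with one equivalent of water then cleaves the S–O bond of the monoester under conditions that leave silyl ethers intact.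

Step 16
Reactants: 23 silyl ether
Product: 24 [(1S,2R,3S,4R,5R,6S)-2,3-bis(acetyloxy)-4,5-dihydroxy-7-oxabicyclo[4.1.0]heptan-1-yl]methyl benzoate (CNP0171674.1)
Conditions: HF·pyridine, pyridine, THF, 0 °C to rt
Reagents that add atoms: none
Why: Fluoride desilylation in a buffered, weakly acidic medium; no alkoxide is formed, which should suppress acetyl migration from O3 to O4 and opening of the oxirane.

## Compound list

1 | methyl 4,6-O-[(R)-benzylidene]-α-D-glucopyranoside | CO[C@@H]1[C@H](O)[C@@H](O)[C@@H]2O[C@H](c3ccccc3)OC[C@H]2O1 | starting material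
2 | methyl 4,6-O-[(R)-benzylidene]-2,3-bis-O-(4-methoxybenzyl)-α-D-glucopyranoside | CO[C@@H]1[C@H](OCc2ccc(OC)cc2)[C@@H](OCc2ccc(OC)cc2)[C@@H]2O[C@H](c3ccccc3)OC[C@H]2O1 | intermediate
3 | methyl 2,3-bis-O-(4-methoxybenzyl)-α-D-glucopyranoside | CO[C@@H]1[C@H](OCc2ccc(OC)cc2)[C@@H](OCc2ccc(OC)cc2)[C@H](O)[C@@H](CO)O1 | intermediate
4 | methyl 6-deoxy-6-iodo-2,3-bis-O-(4-methoxybenzyl)-α-D-glucopyranoside | CO[C@@H]1[C@H](OCc2ccc(OC)cc2)[C@@H](OCc2ccc(OC)cc2)[C@H](O)[C@@H](CI)O1 | intermediate
5 | methyl 4-O-(tert-butyldimethylsilyl)-6-deoxy-6-iodo-2,3-bis-O-(4-methoxybenzyl)-α-D-glucopyranoside | CO[C@@H]1[C@H](OCc2ccc(OC)cc2)[C@@H](OCc2ccc(OC)cc2)[C@H](O[Si](C)(C)C(C)(C)C)[C@@H](CI)O1 | intermediate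
6 | (2R,3R,4R)-4-[(tert-butyldimethylsilyl)oxy]-2,3-bis[(4-methoxybenzyl)oxy]hex-5-enal | O=C[C@H](OCc1ccc(OC)cc1)[C@@H](OCc1ccc(OC)cc1)[C@H](O[Si](C)(C)C(C)(C)C)C=C | intermediate
7 | vinylmagnesium bromide | C=C[Mg]Br | starting material
8 | (3RS,4S,5R,6R)-6-[(tert-butyldimethylsilyl)oxy]-4,5-bis[(4-methoxybenzyl)oxy]octa-1,7-dien-3-ol (both C3 epimers) | C=CC(O)[C@H](OCc1ccc(OC)cc1)[C@@H](OCc1ccc(OC)cc1)[C@H](O[Si](C)(C)C(C)(C)C)C=C | intermediate
9 | (4R,5R,6R)-6-[(tert-butyldimethylsilyl)oxy]-4,5-bis[(4-methoxybenzyl)oxy]octa-1,7-dien-3-one | C=CC(=O)[C@H](OCc1ccc(OC)cc1)[C@@H](OCc1ccc(OC)cc1)[C@H](O[Si](C)(C)C(C)(C)C)C=C | intermediate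
10 | (chloromethyl)(isopropoxy)dimethylsilane | CC(C)O[Si](C)(C)CCl | starting material
11 | (3S,4R,5R,6R)-6-[(tert-butyldimethylsilyl)oxy]-3-{[dimethyl(propan-2-yloxy)silyl]methyl}-4,5-bis[(4-methoxybenzyl)oxy]octa-1,7-dien-3-ol | C=C[C@@](O)(C[Si](C)(C)OC(C)C)[C@H](OCc1ccc(OC)cc1)[C@@H](OCc1ccc(OC)cc1)[C@H](O[Si](C)(C)C(C)(C)C)C=C | intermediate
12 | (2R,3R,4R,5R)-5-[(tert-butyldimethylsilyl)oxy]-2-ethenyl-3,4-bis[(4-methoxybenzyl)oxy]hept-6-ene-1,2-diol | C=C[C@@](O)(CO)[C@H](OCc1ccc(OC)cc1)[C@@H](OCc1ccc(OC)cc1)[C@H](O[Si](C)(C)C(C)(C)C)C=C | intermediate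
13 | benzoyl chloride | O=C(Cl)c1ccccc1 | starting material
14 | (2R,3R,4R,5R)-5-[(tert-butyldimethylsilyl)oxy]-2-ethenyl-2-hydroxy-3,4-bis[(4-methoxybenzyl)oxy]hept-6-en-1-yl benzoate | C=C[C@@](O)(COC(=O)c1ccccc1)[C@H](OCc1ccc(OC)cc1)[C@@H](OCc1ccc(OC)cc1)[C@H](O[Si](C)(C)C(C)(C)C)C=C | intermediate
15 | [(1R,2R,3R,4R)-4-[(tert-butyldimethylsilyl)oxy]-1-hydroxy-2,3-bis[(4-methoxybenzyl)oxy]cyclohex-5-en-1-yl]methyl benzoate | O[C@@]1(COC(=O)c2ccccc2)C=C[C@@H](O[Si](C)(C)C(C)(C)C)[C@H](OCc2ccc(OC)cc2)[C@H]1OCc1ccc(OC)cc1 | intermediate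
16 | [(1R,2R,3R,4R)-4-[(tert-butyldimethylsilyl)oxy]-1,2,3-trihydroxycyclohex-5-en-1-yl]methyl benzoate | O[C@@]1(COC(=O)c2ccccc2)C=C[C@@H](O[Si](C)(C)C(C)(C)C)[C@H](O)[C@H]1O | intermediate
17 | acetic anhydride | CC(=O)OC(C)=O | starting material
18 | [(1R,2R,3R,4R)-2,3-bis(acetyloxy)-4-[(tert-butyldimethylsilyl)oxy]-1-hydroxycyclohex-5-en-1-yl]methyl benzoate | O[C@@]1(COC(=O)c2ccccc2)C=C[C@@H](O[Si](C)(C)C(C)(C)C)[C@H](OC(C)=O)[C@H]1OC(C)=O | intermediate
19 | [(1S,2R,3R,4R,5S,6R)-2,3-bis(acetyloxy)-4-[(tert-butyldimethylsilyl)oxy]-1,5,6-trihydroxycyclohexyl]methyl benzoate | O[C@@]1(COC(=O)c2ccccc2)[C@H](O)[C@H](O)[C@@H](O[Si](C)(C)C(C)(C)C)[C@H](OC(C)=O)[C@H]1OC(C)=O | intermediate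
20 | [(1R,2R,3R,4S,5R,6R)-2,3-bis(acetyloxy)-4-[(tert-butyldimethylsilyl)oxy]-1-hydroxy-5,6-(sulfinyldioxy)cyclohexyl]methyl benzoate (5,6-cyclic sulfite of 19; either configuration at sulfur) | O[C@@]1(COC(=O)c2ccccc2)[C@@H]2OS(=O)O[C@@H]2[C@@H](O[Si](C)(C)C(C)(C)C)[C@H](OC(C)=O)[C@H]1OC(C)=O | intermediate
21 | [(1R,2R,3R,4S,5R,6R)-2,3-bis(acetyloxy)-4-[(tert-butyldimethylsilyl)oxy]-1-hydroxy-5,6-(sulfonyldioxy)cyclohexyl]methyl benzoate | O[C@@]1(COC(=O)c2ccccc2)[C@@H]2OS(=O)(=O)O[C@@H]2[C@@H](O[Si](C)(C)C(C)(C)C)[C@H](OC(C)=O)[C@H]1OC(C)=O | intermediate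
22 | [(1S,2R,3R,4S,5S,6S)-2,3-bis(acetyloxy)-4-[(tert-butyldimethylsilyl)oxy]-5-(sulfooxy)-7-oxabicyclo[4.1.0]heptan-1-yl]methyl benzoate (present as its DBU salt) | CC(=O)O[C@H]1[C@H](O[Si](C)(C)C(C)(C)C)[C@@H](OS(=O)(=O)O)[C@@H]2O[C@]2(COC(=O)c2ccccc2)[C@@H]1OC(C)=O | intermediate
23 | [(1S,2R,3R,4R,5S,6S)-2,3-bis(acetyloxy)-4-[(tert-butyldimethylsilyl)oxy]-5-hydroxy-7-oxabicyclo[4.1.0]heptan-1-yl]methyl benzoate | CC(=O)O[C@H]1[C@H](O[Si](C)(C)C(C)(C)C)[C@@H](O)[C@@H]2O[C@]2(COC(=O)c2ccccc2)[C@@H]1OC(C)=O | intermediate
24 | [(1S,2R,3S,4R,5R,6S)-2,3-bis(acetyloxy)-4,5-dihydroxy-7-oxabicyclo[4.1.0]heptan-1-yl]methyl benzoate | CC(=O)O[C@H]1[C@H](O)[C@@H](O)[C@@H]2O[C@]2(COC(=O)c2ccccc2)[C@@H]1OC(C)=O | target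

Total step count: 16. Longest linear sequence: 16 steps, from 1 to 24.

## Least certain steps

**Step 10 (key step).** Carbene loading may be slow at two vinyl groups that each sit next to a fully substituted or silyloxy-bearing carbon, so the catalyst could decay before closure or intermolecular metathesis could compete. The fallback sets out from 14 and comes back at 15. The silyl ether is removed first (HF·pyridine) to give (2R,3R,4S,5R)-2-ethenyl-2,5-dihydroxy-3,4-bis[(4-methoxybenzyl)oxy]hept-6-en-1-yl benzoate F1, whose free secondary allylic hydroxyl both unblocks the C5 vinyl group and assists loading. Ring-closing metathesis with the same catalyst should then give [(1R,2R,3S,4R)-1,4-dihydroxy-2,3-bis[(4-methoxybenzyl)oxy]cyclohex-5-en-1-yl]methyl benzoate F2, and silylation of the secondary allylic hydroxyl alone (TBSCl, imidazole, DMF) returns to 15.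

**Step 8.** Conjugate addition to, or polymerisation of, the vinyl ketone may compete with carbonyl addition, and facial selectivity may erode if the chelate is not fully formed. The fallback sets out from 6 and comes back at 12, with an alkyne standing in for the vinyl group. LiC≡CSiMe3 (THF, −78 °C) adds to 6 to give (3RS,4S,5R,6R)-6-[(tert-butyldimethylsilyl)oxy]-4,5-bis[(4-methoxybenzyl)oxy]-1-(trimethylsilyl)oct-7-en-1-yn-3-ol F3, and Dess–Martin oxidation gives (4R,5R,6R)-6-[(tert-butyldimethylsilyl)oxy]-4,5-bis[(4-methoxybenzyl)oxy]-1-(trimethylsilyl)oct-7-en-1-yn-3-one F4. The Grignard reagent from 10 should add to the carbonyl of this ynone through the same chelate, giving (3S,4R,5R,6R)-6-[(tert-butyldimethylsilyl)oxy]-3-{[dimethyl(propan-2-yloxy)silyl]methyl}-4,5-bis[(4-methoxybenzyl)oxy]-1-(trimethylsilyl)oct-7-en-1-yn-3-ol F5, which is not isolated. Tamao oxidation (KF, KHCO3, H2O2), which also removes the alkynyl silyl group, gives (2R,3R,4R,5R)-5-[(tert-butyldimethylsilyl)oxy]-2-ethynyl-3,4-bis[(4-methoxybenzyl)oxy]hept-6-ene-1,2-diol F6, and semihydrogenation (H2, Pd/CaCO3 poisoned with Pb(OAc)2, quinoline) returns to 12.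

**Step 13.** Facial selectivity may be poor, or osmylation sluggish, at a cis-alkene flanked by a quaternary carbon whose benzoyloxymethyl group lies on the face to be attacked. The fallback sets out from 18 and comes back at 23, by epoxidation and oxirane migration instead of dihydroxylation and sulfate chemistry. The tertiary hydroxyl is capped (TMSOTf, 2,6-lutidine) to give [(1R,2R,3R,4R)-2,3-bis(acetyloxy)-4-[(tert-butyldimethylsilyl)oxy]-1-[(trimethylsilyl)oxy]cyclohex-5-en-1-yl]methyl benzoate F7, in which both allylic oxygens shield the lower face and none can direct a peracid. mCPBA should then give the 5,6-epoxide F8, with the oxirane oxygen anti to O1 and O4. Citric acid in MeOH removes the trimethylsilyl group to give the corresponding 5,6-epoxy tertiary alcohol F9. A Payne rearrangement (DBU or catalytic KOtBu, THF), in which O1 attacks C6 from the lower face and the more substituted oxirane is favoured, joins the route at 23.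

**Step 15.** Before the ring closes, the C1 alkoxide may take up the neighbouring acetyl or benzoyl group and scramble the esters; the oxirane may also be lost during the acidic sulfate hydrolysis. The fallback goes from 19 straight to 23, without sulfur chemistry or added base, by Mitsunobu cyclodehydration (PPh3, DIAD, toluene). Only the oxyphosphonium at O6 has an antiperiplanar internal nucleophile (O1), so the oxirane should form with inversion at C6, while activation at O5 is unproductive and reversible. No new compound is made on the way.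

## Further compounds

F1 | step 10 | (2R,3R,4S,5R)-2-ethenyl-2,5-dihydroxy-3,4-bis[(4-methoxybenzyl)oxy]hept-6-en-1-yl benzoate | C=C[C@@](O)(COC(=O)c1ccccc1)[C@H](OCc1ccc(OC)cc1)[C@@H](OCc1ccc(OC)cc1)[C@H](O)C=C
F2 | step 10 | [(1R,2R,3S,4R)-1,4-dihydroxy-2,3-bis[(4-methoxybenzyl)oxy]cyclohex-5-en-1-yl]methyl benzoate | O[C@@]1(COC(=O)c2ccccc2)C=C[C@@H](O)[C@H](OCc2ccc(OC)cc2)[C@H]1OCc1ccc(OC)cc1
F3 | step 8 | (3RS,4S,5R,6R)-6-[(tert-butyldimethylsilyl)oxy]-4,5-bis[(4-methoxybenzyl)oxy]-1-(trimethylsilyl)oct-7-en-1-yn-3-ol | C[Si](C)(C)C#CC(O)[C@H](OCc1ccc(OC)cc1)[C@@H](OCc1ccc(OC)cc1)[C@H](O[Si](C)(C)C(C)(C)C)C=C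
F4 | step 8 | (4R,5R,6R)-6-[(tert-butyldimethylsilyl)oxy]-4,5-bis[(4-methoxybenzyl)oxy]-1-(trimethylsilyl)oct-7-en-1-yn-3-one | C[Si](C)(C)C#CC(=O)[C@H](OCc1ccc(OC)cc1)[C@@H](OCc1ccc(OC)cc1)[C@H](O[Si](C)(C)C(C)(C)C)C=C
F5 | step 8 | (3S,4R,5R,6R)-6-[(tert-butyldimethylsilyl)oxy]-3-{[dimethyl(propan-2-yloxy)silyl]methyl}-4,5-bis[(4-methoxybenzyl)oxy]-1-(trimethylsilyl)oct-7-en-1-yn-3-ol | C[Si](C)(C)C#C[C@@](O)(C[Si](C)(C)OC(C)C)[C@H](OCc1ccc(OC)cc1)[C@@H](OCc1ccc(OC)cc1)[C@H](O[Si](C)(C)C(C)(C)C)C=C
F6 | step 8 | (2R,3R,4R,5R)-5-[(tert-butyldimethylsilyl)oxy]-2-ethynyl-3,4-bis[(4-methoxybenzyl)oxy]hept-6-ene-1,2-diol | C#C[C@@](O)(CO)[C@H](OCc1ccc(OC)cc1)[C@@H](OCc1ccc(OC)cc1)[C@H](O[Si](C)(C)C(C)(C)C)C=C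
F7 | step 13 | [(1R,2R,3R,4R)-2,3-bis(acetyloxy)-4-[(tert-butyldimethylsilyl)oxy]-1-[(trimethylsilyl)oxy]cyclohex-5-en-1-yl]methyl benzoate | C[Si](C)(C)O[C@@]1(COC(=O)c2ccccc2)C=C[C@@H](O[Si](C)(C)C(C)(C)C)[C@H](OC(C)=O)[C@H]1OC(C)=O
F8 | step 13 | 5,6-epoxide of F7 with the oxirane oxygen anti to O1 and O4 | C[Si](C)(C)O[C@@]1(COC(=O)c2ccccc2)[C@@H]2O[C@@H]2[C@@H](O[Si](C)(C)C(C)(C)C)[C@H](OC(C)=O)[C@H]1OC(C)=O
F9 | step 13 | 5,6-epoxy tertiary alcohol from F8 (oxirane oxygen anti to O1 and O4) | O[C@@]1(COC(=O)c2ccccc2)[C@@H]2O[C@@H]2[C@@H](O[Si](C)(C)C(C)(C)C)[C@H](OC(C)=O)[C@H]1OC(C)=O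
F0 | step 15 | none | none
A1 | alternative 1 | benzoic acid | O=C(O)c1ccccc1
A2 | alternative 1 | (1S,2R)-1,2-dihydroxycyclohexa-3,5-diene-1-carboxylic acid | C1=CC=C[C@@](O)(C(=O)O)[C@@H]1O
A3 | alternative 2 | [(5S,6S)-5,6-bis(acetyloxy)cyclohexa-1,3-dien-1-yl]methyl benzoate | CC(=O)O[C@H]1C=CC=C(COC(=O)c2ccccc2)[C@@H]1OC(C)=O
A4 | alternative 2 | [7,8-bis(acetyloxy)-2,3-dioxabicyclo[2.2.2]oct-5-en-1-yl]methyl benzoate, peroxide bridge from C1 to C4 on the face of the C2 acetoxy group | CC(=O)O[C@H]1[C@H]2C=C[C@](COC(=O)c3ccccc3)(OO2)[C@@H]1OC(C)=O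
A5 | alternative 2 | [(1R,2R,3S,4R)-2,3-bis(acetyloxy)-1,4-dihydroxycyclohex-5-en-1-yl]methyl benzoate | O[C@@]1(COC(=O)c2ccccc2)C=C[C@@H](O)[C@H](OC(C)=O)[C@H]1OC(C)=O
A6 | alternative 3 | meso 4-(benzoyloxymethyl)-4-hydroxy-2,3:5,6-diepoxycyclohexanone, both oxiranes anti to the hydroxyl | O=C1[C@@H]2O[C@@H]2[C@](O)(COC(=O)c2ccccc2)[C@@H]2O[C@H]12
A7 | alternative 3 | C1–C6 oxirane with C5 hydroxyl, C4 ketone and intact C2–C3 oxirane | O1[C@H]2C(=O)[C@@H](O)[C@@H]3O[C@]3(COC(=O)c3ccccc3)[C@@H]12
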